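Time is the axis shared by the runs below, each read up to 12 h.

| flask | starting material | free catalyst | product | time |
|---|---|---|---|---|
| cedar | 120 mM | 3.60 mM |  |  |
| larch | 60.0 mM | 3.60 mM |  |  |
| oak | 120 mM | 1.80 mM |  |  |
| ash | 360 mM | 3.60 mM |  |  |
| birch | 120 mM | 3.60 mM | 36.0 mM | 12 h |

| run | time / h | [starting material] / mM |
|---|---|---|
| cedar run | 0.48 | 115.0 |
| cedar run | 1.1 | 108.5 |
| cedar run | 2.4 | 98.0 |
| cedar run | 5.4 | 79.7 |
| cedar run | 12 | 61.3 |
| larch run | 0.48 | 57.1 |
| larch run | 1.1 | 52.4 |
| larch run | 2.4 | 47.5 |
| larch run | 5.4 | 38.3 |
| larch run | 12 | 30.5 |
| oak run | 0.48 | 118.7 |
| oak run | 1.1 | 114.9 |
| oak run | 2.4 | 109.1 |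
| oak run | 5.4 | 97.9 |
| oak run | 12 | 82.1 |
| ash run | 0.48 | 350.5 |
| ash run | 1.1 | 336.9 |
| ash run | 2.4 | 312.9 |
| ash run | 5.4 | 265.7 |
| ash run | 12 | 195.6 |

(readings scatter by 0.4 mM)

- Overall: starting material -> product, with free catalyst as catalyst.
- Constant volume, constant temperature.
- Readings of a species count what is bound in complexes too.
- An order is taken over about fifteen percent of the charge, up and down.

- reaction order in [free catalyst] at the outset, round the charge of the cedar run, defined at two percent of the starting material turned into product
- reaction order in [starting material] at the outset, round the charge of the cedar run, defined at two percent of the starting material turned into product (one fixed amount of product, the same in the runs compared)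
- the larch run starts with 60.0 mM less of starting material than the cedar run, and with no product. Compared where both hold the same amount of starting material, once fifteen percent of what the larch run was charged with has turned into product, is the larch run faster, slower or alike (within a tenth)?
- starting material in the birch run at 12 h, as a share of the starting material charged

In the opening 0.48 h, the flasks with 3.60 mM of free catalyst lose starting material at 6.04 mM h⁻¹ in the larch run, 10.4 mM h⁻¹ in the cedar run and 19.8 mM h⁻¹ in the ash run. Read between larch and ash, the rate follows the charge to the power 0.662. In the middle stretch, the cedar run still holds 66.4% of its charge at 5.4 h.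

The end stretch, from 5.4 h to 12 h, tests whether the slowing follows the product made. Retained activity is the rate in that window divided by the opening rate, once the opening rate has been scaled by that power to the starting material in the window. It reads 0.278 in the larch run, 0.375 in the cedar run and 0.714 in the ash run. Over the same window, the ratio of product to starting material is 0.744 in the larch run and 0.561 in the ash run. Retained activity therefore spreads wider between these runs, by 2.57, than that ratio does, by 1.33.

The reckoning here therefore treats added product as a small correction to a run that has the same charges. Birch is the cedar run plus product equal to 30.0% of its charge. The baseline share, the fraction of the charge left at 12 h with cedar's charges and no added product, is 51.1%, and the correction is set at zero within the reading.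

The forecast gives 1.2 and 0.65 for the orders, faster for the comparison and 65% for birch, which is 14 percentage points above the baseline. Its ground is the reading “so the reaction is reversible”.

The flask gives 1.1 and 0.70 for the orders, faster for the comparison and 50.4% for birch.

    free catalyst + starting material ⇌ catalyst-substrate complex (64.80 M⁻¹ h⁻¹, 2.344 h⁻¹)
    catalyst-substrate complex → product + free catalyst (11.66 h⁻¹)
    2 free catalyst → 2 spent catalyst (75.24 M⁻¹ h⁻¹)
    free catalyst + impurity → spent catalyst

The birch run keeps 50.4% of its charge at 12 h, 0.70 points under the baseline share of 51.1%. In the birch run, the impurity took 0.520 mM of the free catalyst at once, 14.4% of the free catalyst charged. For the following 12 h, catalyst-substrate complex gave product while free catalyst paired off into spent catalyst (catalyst deactivation), with the added 36.0 mM of product as an onlooker. The larch run, charged with 60.0 mM, held 50.8% of that charge at 12 h, 0.25 points under the baseline share, and its product made came to half of that charge at 12.2 h.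

The readings come from a simulation with constants of no real substance, and the scatter is random.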